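- Read the runs below for one thing: treat intermediate and target in a hot flask as one pool whose exchange has stopped, and reckon with what that leaves free, the size of the pool.

| flask | substrate | coupling partner | temperature | remark | time |
|---|---|---|---|---|---|
| dawn | 20 mM | 50 mM | 85 °C | run made earlier |  |
| summer | 20 mM | 79 mM | 96 °C | run made earlier |  |
| winter | 10 mM | 36 mM | 85 °C | run made earlier |  |
| cedar | 20 mM | 36.0 mM |  | at 80 °C until 2.0 h, from then on at 100 °C | 3.0 h |
| ash | 20 mM | 36.0 mM | 80 °C |  | 3.0 h |
| larch | 20 mM | 36.0 mM | 100 °C |  | 3.0 h |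

dawn run (percent of the substrate charged)

| time / h | intermediate / % | target / % | substrate / % |
|---|---|---|---|
| 0.500 | 32.8 | 9.8 | 32.0 |
| 1.00 | 29.0 | 22.2 | 11.4 |
| 1.50 | 21.2 | 33.3 | 3.8 |
| 2.00 | 15.2 | 39.4 | 2.3 |
| 2.50 | 11.3 | 43.3 | 1.2 |
| 3.00 | 8.2 | 45.4 | 1.1 |
| 4.00 | 5.9 | 47.7 | 0.2 |

summer run (percent of the substrate charged)

| time / min | intermediate / % | target / % | substrate / % |
|---|---|---|---|
| 5.00 | 24.7 | 2.3 | 56.0 |
| 15.0 | 33.3 | 14.3 | 19.4 |
| 25.0 | 27.0 | 26.0 | 7.7 |
| 40.0 | 16.5 | 35.3 | 2.2 |
| 50.0 | 11.6 | 39.5 | 1.6 |
| 80.0 | 6.5 | 45.1 | 0.5 |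
| 120 | 6.1 | 46.6 | 0.1 |

winter run (percent of the substrate charged)

| time / h | intermediate / % | target / % | substrate / % |
|---|---|---|---|
| 0.250 | 19.9 | 2.5 | 61.6 |
| 0.500 | 26.6 | 7.4 | 37.9 |
| 1.00 | 25.1 | 19.4 | 15.7 |
| 2.00 | 14.0 | 34.0 | 3.9 |
| 4.00 | 6.1 | 42.6 | 0.9 |

(each reading ± 0.3 percentage points)

- what was read earlier has a scatter of 0.3 percentage points, one standard deviation

- which flask leads in amount of intermediate, in percent of the substrate charged ("all alike" within 1.5 percentage points) (cedar / ash / larch / all alike)
- how much intermediate is there at the end, in percent of the substrate charged: cedar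
- how much intermediate is there at the end, in percent of the substrate charged: ash
- how much intermediate is there at the end, in percent of the substrate charged: larch

- The summer run is slowing but still moving: between 80.0 min and 120 min intermediate reads 6.5% and then 6.1%, while target still climbs from 45.1% to 46.6%. Its last reading gives intermediate over intermediate plus target as 0.116, and I call this the resting share, a late reading with its scatter that I use in place of an equilibrium fraction. The last dawn reading gives 0.110.
- Larch is hotter than summer, so I take its end as standing near this share, and if its pool matched summer's 52.7%, it would hold 6.11% intermediate.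
- That pool is the weak link, since larch has 36.0 mM of coupling partner against summer's 79 mM. From dawn to winter the pool falls from 53.6% to 48.7% as partner falls from 50 mM to 36 mM, though winter also had less substrate. Taken as the odds of pool against the unseen rest, that is an order of 0.597. Carried to larch, the pool is 41.1%, so I commit to 4.75% intermediate.
- Cedar ends with 1.00 h hot after a cool start, so I give it winter's pool and 5.65%. Dawn at 3.00 h still holds 8.2%, above the 6.20% that the share gives, so I expect the cooler ash to lead.
- The forecast also picks ash, with cedar 5.8%, ash 15.2% and larch 5.5%, on the ground that “Larch reaches equilibrium”; its larch stands above mine.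
- The flask gives ash in the lead, with cedar 5.41%, ash 16.3% and larch 4.40%, so the forecast stands; larch's answer moves by 5 points at a reading as early as 0.561 h. Larch has not come to rest: left until 30.0 h, its intermediate goes to 6.90%, its target from 32.9% to 60.3%, and its dormant form falls from 49.1% to 11.3%. Its resting share moves from 0.118 to 0.103.

    intermediate ⇌ target (K = 8.90, k = 0.0540 min⁻¹, Ea = 97.0 kJ mol⁻¹, ΔH = −12.0 kJ mol⁻¹)
    substrate + coupling partner → intermediate + released group (k = 1.20 L mol⁻¹ min⁻¹, Ea = 57.0 kJ mol⁻¹)
    substrate → decomposition product (k = 2.40 × 10⁻⁵ min⁻¹, Ea = 125 kJ mol⁻¹)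
    substrate ⇌ dormant form (K = 19.0, k = 0.0580 min⁻¹, Ea = 109 kJ mol⁻¹, ΔH = 12.0 kJ mol⁻¹)
    intermediate ⇌ isomer of the product (K = 3.10, k = 0.0200 min⁻¹, Ea = 126 kJ mol⁻¹, ΔH = −45.0 kJ mol⁻¹)
    (constants at 100 °C)

- The flask cedar left until 2.0 h at 80 °C holds a pool for which the resting share gives 5.84% intermediate. The computed value is 24.1%, so that flask stands far from rest.

The earlier runs and the new flask are simulated for substances that don't exist; scatter was added.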